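**Assumption:** 2,4,6-trihydroxytoluene, (+)-catechin and Eschenmoser's salt are taken as commercial. The final coupling is assumed to favour catechin C8 over C6 by about 2–3:1 (estimated from related catechin alkylations, not measured for this electrophile), with the isomers separated by preparative HPLC.

## Retrosynthetic overview

1. Pilosanol B ⇒ cut the C8–CH2 bond: (+)-catechin (C8 nucleophile, carries both stereocentres) plus the o-quinone methide (o-QM) of the acylphloroglucinol half, photogenerated from its Mannich base.
2. Mannich base ⇒ acylphloroglucinol monomer (one free aromatic C–H) plus Eschenmoser's salt.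
3. Monomer ⇒ 2,4,6-trihydroxytoluene plus isobutyryl chloride (Friedel–Crafts); the ortho-OMe is placed by 4,6-di-O-benzylation, 2-O-methylation, hydrogenolysis.
4. Ring formation: none. Both aromatic rings and the pyran ring are bought intact; the route only joins them.

## Route

**Step 1**
Reactants: 1, 2,4,6-trihydroxytoluene; 2, isobutyryl chloride
Product: 3, 1-(2,4,6-trihydroxy-3-methylphenyl)-2-methylpropan-1-one
Conditions: AlCl3 (3.5 equiv), PhNO2, rt → 65 °C; aq. HCl work-up
Reagents that add atoms: isobutyryl chloride, CC(C)C(=O)Cl
Why: Friedel–Crafts C-acylation of the electron-rich triol; the two free ring carbons are equivalent, so one regioisomer forms, and the first acyl group deactivates the ring toward a second.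

**Step 2**
Reactants: 3; 4, benzyl bromide
Product: 5, 1-[4,6-bis(benzyloxy)-2-hydroxy-3-methylphenyl]-2-methylpropan-1-one (free OH is the one between the acyl group and the C-methyl)
Conditions: BnBr (2.05 equiv), K2CO3, DMF, 0 °C → rt; chromatography
Reagents that add atoms: benzyl bromide, BrCc1ccccc1
Why: Williamson O-alkylation; the non-chelated 4-OH (para to C=O) reacts first, then the less hindered ortho 6-OH, while the 2-OH, buttressed by the adjacent methyl into the C=O hydrogen bond, stays free (the selectivity I recall for partial alkylation of 3-methylphloroacylphenones).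

**Step 3**
Reactants: 5; 6, iodomethane
Product: 7, 1-[4,6-bis(benzyloxy)-2-methoxy-3-methylphenyl]-2-methylpropan-1-one
Conditions: MeI (3 equiv), K2CO3, DMF, 50 °C
Reagents that add atoms: iodomethane, CI
Why: forcing Williamson methylation of the only remaining (chelated) phenol, so the OMe position is unambiguous; K2CO3 does not enolise the hindered ketone.

**Step 4**
Reactants: 7
Product: 8, 1-(2,4-dihydroxy-6-methoxy-5-methylphenyl)-2-methylpropan-1-one (OMe ortho to C=O and next to the C-methyl; the one free ring C–H lies between the two OH groups)
Conditions: H2 (1 atm), 10% Pd/C, EtOAc–MeOH, rt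
Reagents that add atoms: none
Why: Pd-catalysed hydrogenolysis of the two benzyl aryl ethers; the hindered, phenol-conjugated aryl ketone and the aryl methyl ether are inert under these conditions.

**Step 5**
Reactants: 8; 9, Eschenmoser's salt (N,N-dimethylmethyleneiminium iodide)
Product: 10, 1-{3-[(dimethylamino)methyl]-2,4-dihydroxy-6-methoxy-5-methylphenyl}-2-methylpropan-1-one (isolated as the phenolate/ammonium zwitterion)
Conditions: Me2N+=CH2 I− (1.0 equiv), MeCN, 0 °C → rt; aq. NaHCO3 work-up, keep ≤ 25 °C
Reagents that add atoms: Eschenmoser's salt, C=[N+](C)C.[I-]
Why: Mannich aminomethylation by a preformed iminium ion at the only free ring carbon; with no free formaldehyde, the methylene-bis dimer is not expected.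

**Step 6**
Reactants: 10; 11, (+)-catechin, (2R,3S)
Product: 12, pilosanol B, 1-[3-{[(2R,3S)-2-(3,4-dihydroxyphenyl)-3,5,7-trihydroxy-3,4-dihydro-2H-chromen-8-yl]methyl}-2,4-dihydroxy-6-methoxy-5-methylphenyl]-2-methylpropan-1-one
Conditions: 11 (3 equiv), hν 365 nm (LED), degassed MeCN / pH 7.0 phosphate buffer (1:1), 15 °C, Ar; Sephadex LH-20 then RP-HPLC to remove the 6-linked isomer and recover excess 11
Reagents that add atoms: none beyond reactants 10 and 11 (Me2NH is lost)
Why: Proposed new method: zwitterionic 10 absorbs at 365 nm, where catechin is transparent, and excited-state charge shift from the phenolate oxygen into the ring should expel Me2NH from the ortho benzylic carbon to give the acyl-stabilised o-QM; catechin C8 (ortho to 7-OH, para to 5-OH) then adds in a Friedel–Crafts/Michael step and rearomatises, while water, amine and O-adducts are reversible and funnel to the C–C product; no stereocentre is touched (neutral pH, 15 °C, flavan not excited), so (2R,3S) is carried over from catechin; the closest known chemistry is UV photodeamination of simple o-hydroxybenzylamine Mannich bases and ammonium salts to o-QMs, and thermal o-QM alkylation of phloroglucinols.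

## Compound list

1 | 2,4,6-trihydroxytoluene | Cc1c(O)cc(O)cc1O | starting material
2 | isobutyryl chloride | CC(C)C(=O)Cl | starting material
3 | 1-(2,4,6-trihydroxy-3-methylphenyl)-2-methylpropan-1-one | CC(C)C(=O)c1c(O)cc(O)c(C)c1O | intermediate
4 | benzyl bromide | BrCc1ccccc1 | starting material
5 | 1-[4,6-bis(benzyloxy)-2-hydroxy-3-methylphenyl]-2-methylpropan-1-one | CC(C)C(=O)c1c(OCc2ccccc2)cc(OCc2ccccc2)c(C)c1O | intermediate
6 | iodomethane | CI | starting material
7 | 1-[4,6-bis(benzyloxy)-2-methoxy-3-methylphenyl]-2-methylpropan-1-one | COc1c(C)c(OCc2ccccc2)cc(OCc2ccccc2)c1C(=O)C(C)C | intermediate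
8 | 1-(2,4-dihydroxy-6-methoxy-5-methylphenyl)-2-methylpropan-1-one | COc1c(C)c(O)cc(O)c1C(=O)C(C)C | intermediate
9 | Eschenmoser's salt | C=[N+](C)C.[I-] | starting material
10 | 1-{3-[(dimethylamino)methyl]-2,4-dihydroxy-6-methoxy-5-methylphenyl}-2-methylpropan-1-one | COc1c(C)c(O)c(CN(C)C)c(O)c1C(=O)C(C)C | intermediate
11 | (+)-catechin, (2R,3S) | Oc1cc(O)c2c(c1)O[C@H](c1ccc(O)c(O)c1)[C@@H](O)C2 | starting material
12 | pilosanol B | COc1c(C)c(O)c(Cc2c(O)cc(O)c3c2O[C@H](c2ccc(O)c(O)c2)[C@@H](O)C3)c(O)c1C(=O)C(C)C | target

## Summary

Total steps: 6. Longest linear sequence: 6 (from 2,4,6-trihydroxytoluene; catechin enters in the last step).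

Steps most likely to fail:

1. **Step 6 (new photochemical coupling).** Risks: fast excited-state proton transfer to the ketone may make the quantum yield low; C6 alkylation competes with C8; the o-QM may self-condense to the methylene-bis dimer. Fallback (known chemistry): N-methylate 10 with MeI and release the same o-QM thermally with mild base (iPr2NEt or NaOAc, MeCN/H2O, rt) in the presence of excess catechin, the classical Mannich-salt o-QM Friedel–Crafts alkylation used for methylene-bridged acylphloroglucinols.

2. **Step 2 (4,6- versus 2,4-dibenzylation).** Risk: the regioisomer and over- or C-benzylated by-products lower the yield, and the isomers may be hard to separate. Fallback: use symmetry in place of O-differentiation. Start from 2,6-dihydroxy-4-methoxybenzaldehyde, where the two carbons flanking OMe are equivalent; C-acylate one, C-methylate the other, then reduce CHO to CH2OH (NaBH4) so the aldehyde carbon becomes the bridging CH2 through the benzylic alcohol as o-QM precursor.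

3. **Step 5 (Mannich base isolation and stability).** Risk: premature loss of amine and self-condensation; the zwitterion is hard to purify. Fallback: reverse the polarity. Aminomethylate (+)-catechin (Eschenmoser's salt), purify the 8-isomer once, and use monomer 8, with its single free C–H, as the nucleophile; this also settles C8 versus C6 before the coupling.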